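**Plan**

- Numbering: both halves are numbered as chromans. Ring A is the 5,7-dihydroxy-6-acyl unit and ring B is the chroman that carries the chain at its C6.
- Cuts: first the ring A C6–C(=O) bond (aryllithium plus Weinreb amide). Then O1–C8a, C4–C4a and O1–C2 of ring A (aryne plus enal), and C4–C4a and O1–C2 of ring B (phenol plus diene).
- Enabling feature: in ring A, O1 on C8a and C4 on C4a sit on neighbouring arene carbons, and C4a lies directly beside the oxygen-bearing C5. A 3-alkoxyaryne gives this pattern when it takes up a carbonyl group, with oxygen at the remote carbon and carbon next to the alkoxy group.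
- Forward: phloroglucinol 1 is taken to silylaryl triflate 7, and its aryne closes the ring A pyran with 3-methylbut-2-enal 8 (chromene 12, hydrogenated to chroman 13). The ring B pyran is closed separately from ester 14 and isoprene 15 and carried to amide 18; C6 lithiation of 13 joins the halves (21) and acid frees target 22.
- The methoxymethyl (MOM) ethers serve three purposes. They tolerate s-BuLi where benzyl ethers risk benzylic deprotonation, the C5 one polarises the aryne, and the pair directs the late lithiation to C6 rather than C8.
- Stereochemistry: the target is achiral (both C2 atoms carry two methyl groups), so no stereocentre has to be set.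

Key step: step 6

Remark: methyl 3-(4-hydroxyphenyl)propanoate is taken as the commercial form of 3-(4-hydroxyphenyl)propanoic acid. Silylphenol 6 is carried into step 5 as crude material without chromatography.

**Step 1**
Reactants: 1 phloroglucinol
Product: 2 3,5-bis(methoxymethoxy)phenol
Conditions: NaH (2.0 equiv), MOMCl (2.0 equiv), DMF, 0 °C → rt; chromatography
Reagents that add atoms: chloromethyl methyl ether (MOMCl), COCCl
Why: Williamson-type O-alkylation of the phenoxide by the hard chloromethyl ether should stop statistically at the bis-ether with two equivalents of reagent, and the separable mono-ether can be resubmitted.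

**Step 2**
Reactants: 2 3,5-bis(methoxymethoxy)phenol
Product: 3 3,5-bis(methoxymethoxy)phenyl N,N-diethylcarbamate
Conditions: NaH, ClC(O)NEt2, THF, 0 °C → rt
Reagents that add atoms: N,N-diethylcarbamoyl chloride, CCN(CC)C(=O)Cl
Why: O-carbamoylation of the sodium phenoxide installs the strongest oxygen-based directing group for ortho-metalation, and the MOM acetals are inert to base.

**Step 3**
Reactants: 3 3,5-bis(methoxymethoxy)phenyl N,N-diethylcarbamate
Product: 5 3,5-bis(methoxymethoxy)-2-(trimethylsilyl)phenyl N,N-diethylcarbamate, via 2-lithio carbamate 4 (not isolated)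
Conditions: s-BuLi, TMEDA, THF, −78 °C; then Me3SiCl, −78 °C → rt
Reagents that add atoms: chlorotrimethylsilane, C[Si](C)(C)Cl
Why: Directed ortho-metalation should remove the proton between the carbamate and a MOM ether (cooperative direction, two equivalent sites) in preference to the one between the two weaker MOM directors, and quenching at −78 °C forestalls the anionic ortho-Fries shift.

**Step 4**
Reactants: 5 3,5-bis(methoxymethoxy)-2-(trimethylsilyl)phenyl N,N-diethylcarbamate
Product: 6 3,5-bis(methoxymethoxy)-2-(trimethylsilyl)phenol
Conditions: LiAlH4, THF, 0 → 50 °C; aq. KNaC4H4O6 work-up, crude product used directly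
Reagents that add atoms: none
Why: Hydride reduction of the aryl carbamate expels the phenoxide under non-acidic conditions, which spare the MOM acetals and the acid-labile C–Si bond.

**Step 5**
Reactants: 6 3,5-bis(methoxymethoxy)-2-(trimethylsilyl)phenol
Product: 7 3,5-bis(methoxymethoxy)-2-(trimethylsilyl)phenyl trifluoromethanesulfonate
Conditions: PhNTf2, DBU, MeCN, rt
Reagents that add atoms: N-phenylbis(trifluoromethanesulfonimide), O=S(=O)(N(c1ccccc1)S(=O)(=O)C(F)(F)F)C(F)(F)F
Why: O-sulfonylation of the amidine-generated phenoxide with the mild triflyl donor keeps the medium basic throughout, so neither protodesilylation nor acetal activation should compete.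

**Step 6**
Reactants: 7 3,5-bis(methoxymethoxy)-2-(trimethylsilyl)phenyl trifluoromethanesulfonate; 8 3-methylbut-2-enal
Product: 12 5,7-bis(methoxymethoxy)-2,2-dimethyl-2H-chromene, via 3,5-bis(methoxymethoxy)benzyne 9 (not isolated), via benzoxete 10 (not isolated), via ortho-quinone methide 11 (not isolated)
Conditions: CsF (3 equiv), 8 (4 equiv), MeCN, rt → 40 °C, slow addition of 7
Reagents that add atoms: none
Why: Fluoride attacks silicon in 7 and triflate departs to give aryne 9, whose future C8a is attacked by the carbonyl oxygen of 8 while the developing aryl anion at C4a closes on the carbonyl carbon (formal [2+2]) to give benzoxete 10. Strain-driven 4π opening of 10 breaks the first-formed O–C4 bond and gives ortho-quinone methide 11, a 1-oxatriene whose thermal disrotatory oxa-6π electrocyclisation joins O1 to the dimethyl-bearing C2 and restores aromaticity. The closest known reaction type is the fluoride-triggered union of silylaryl triflates with α,β-unsaturated aldehydes to give 2H-chromenes, so this is an application of established aryne chemistry. The single ring closed, the ring A pyran, closes by this six-electron pericyclic process, and no stereocentre arises because C2 carries two methyl groups. The step needs oxygen at C8a and carbon at C4a: the σ-withdrawing C5 methoxymethoxy group distorts the aryne so that the remote carbon is the electrophilic one and negative charge builds up next to the C5 oxygen, while the C7 group is too distant to overturn this. Excess 8 and slow release of 9 should suppress capture of 11 by a second aryne and the ene reaction at the allylic methyl groups, and the fully substituted β-carbon of 8 disfavours the alternative [4+2] closure.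

**Step 7**
Reactants: 12 5,7-bis(methoxymethoxy)-2,2-dimethyl-2H-chromene
Product: 13 5,7-bis(methoxymethoxy)-2,2-dimethylchroman
Conditions: H2 (1 atm), 10% Pd/C, EtOAc, rt
Reagents that add atoms: none
Why: Heterogeneous catalytic hydrogenation should saturate the styrene-type C3–C4 alkene quickly while the MOM acetals, aryl ethers and arene stay untouched, and it removes the alkene before butyllithium is used.

**Step 8**
Reactants: 14 methyl 3-(4-hydroxyphenyl)propanoate; 15 isoprene
Product: 17 methyl 3-(2,2-dimethylchroman-6-yl)propanoate, via ortho-prenylphenol 16 (not isolated)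
Conditions: AgOTf (AgOSO2CF3, 5 mol %), 15 (3 equiv), ClCH2CH2Cl, rt, sealed flask
Reagents that add atoms: none
Why: Friedel–Crafts prenylation ortho to the hydroxyl (para position blocked, both ortho sites equivalent) followed by Markovnikov hydroalkoxylation of the trisubstituted alkene of 16 is a known one-pot chroman synthesis from phenols and isoprene, and it closes the ring B pyran.

**Step 9**
Reactants: 17 methyl 3-(2,2-dimethylchroman-6-yl)propanoate
Product: 18 3-(2,2-dimethylchroman-6-yl)-N-methoxy-N-methylpropanamide
Conditions: MeNH(OMe)·HCl, iPrMgCl, THF, −20 → 0 °C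
Reagents that add atoms: N,O-dimethylhydroxylamine hydrochloride, CNOC.Cl
Why: Direct aminolysis of the methyl ester by the magnesium amide of N,O-dimethylhydroxylamine (Weinreb amide formation) runs below 0 °C and leaves the chroman ether untouched.

**Step 10**
Reactants: 13 5,7-bis(methoxymethoxy)-2,2-dimethylchroman; 18 3-(2,2-dimethylchroman-6-yl)-N-methoxy-N-methylpropanamide
Product: 21 1-[5,7-bis(methoxymethoxy)-2,2-dimethylchroman-6-yl]-3-(2,2-dimethylchroman-6-yl)propan-1-one, via 6-lithiochroman 19 (not isolated), via tetrahedral lithium adduct 20 (not isolated)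
Conditions: n-BuLi, THF, 0 °C; then 18, −78 → 0 °C; H2O quench
Reagents that add atoms: none
Why: Directed ortho-metalation followed by Weinreb ketone synthesis should work because C6–H lies between two chelating MOM ethers whereas C8–H has only one beside the non-chelating ring oxygen, and the chelated adduct 20 persists until the quench and so excludes over-addition.

**Step 11**
Reactants: 21 1-[5,7-bis(methoxymethoxy)-2,2-dimethylchroman-6-yl]-3-(2,2-dimethylchroman-6-yl)propan-1-one
Product: 22 1-(5,7-dihydroxy-2,2-dimethylchroman-6-yl)-3-(2,2-dimethylchroman-6-yl)propan-1-one (CNP0080574.0)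
Conditions: HCl (1.25 M in MeOH), 40 °C
Reagents that add atoms: none
Why: Acid-catalysed acetal exchange with methanol (MOM cleavage) frees both phenols, each hydrogen-bonded to the C6 carbonyl, under conditions too mild to open either tertiary chroman ether and shift the acyl pattern.

**Compound list**

1 | phloroglucinol | Oc1cc(O)cc(O)c1 | starting material
2 | 3,5-bis(methoxymethoxy)phenol | COCOc1cc(O)cc(OCOC)c1 | intermediate
3 | 3,5-bis(methoxymethoxy)phenyl N,N-diethylcarbamate | CCN(CC)C(=O)Oc1cc(OCOC)cc(OCOC)c1 | intermediate
4 | 2-lithio-3,5-bis(methoxymethoxy)phenyl N,N-diethylcarbamate | [Li]c1c(OC(=O)N(CC)CC)cc(OCOC)cc1OCOC | intermediate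
5 | 3,5-bis(methoxymethoxy)-2-(trimethylsilyl)phenyl N,N-diethylcarbamate | CCN(CC)C(=O)Oc1cc(OCOC)cc(OCOC)c1[Si](C)(C)C | intermediate
6 | 3,5-bis(methoxymethoxy)-2-(trimethylsilyl)phenol | COCOc1cc(O)c([Si](C)(C)C)c(OCOC)c1 | intermediate
7 | 3,5-bis(methoxymethoxy)-2-(trimethylsilyl)phenyl trifluoromethanesulfonate | COCOc1cc(OCOC)c([Si](C)(C)C)c(OS(=O)(=O)C(F)(F)F)c1 | intermediate
8 | 3-methylbut-2-enal | CC(C)=CC=O | starting material
9 | 3,5-bis(methoxymethoxy)benzyne | C1#CC(OCOC)=CC(OCOC)=C1 | intermediate
10 | 3,5-bis(methoxymethoxy)-2-(2-methylprop-1-enyl)-2H-benzo[b]oxete (racemic, transient) | CC(C)=CC1Oc2cc(OCOC)cc(OCOC)c12 | intermediate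
11 | (6Z)-3,5-bis(methoxymethoxy)-6-(3-methylbut-2-enylidene)cyclohexa-2,4-dien-1-one | CC(C)=C/C=C1\C(=O)C=C(OCOC)C=C1OCOC | intermediate
12 | 5,7-bis(methoxymethoxy)-2,2-dimethyl-2H-chromene | CC1(C)C=Cc2c(OCOC)cc(OCOC)cc2O1 | intermediate
13 | 5,7-bis(methoxymethoxy)-2,2-dimethylchroman | CC1(C)CCc2c(OCOC)cc(OCOC)cc2O1 | intermediate
14 | methyl 3-(4-hydroxyphenyl)propanoate | COC(=O)CCc1ccc(O)cc1 | starting material
15 | isoprene | C=CC(C)=C | starting material
16 | methyl 3-[4-hydroxy-3-(3-methylbut-2-enyl)phenyl]propanoate | COC(=O)CCc1ccc(O)c(CC=C(C)C)c1 | intermediate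
17 | methyl 3-(2,2-dimethylchroman-6-yl)propanoate | COC(=O)CCc1ccc2c(c1)CCC(C)(C)O2 | intermediate
18 | 3-(2,2-dimethylchroman-6-yl)-N-methoxy-N-methylpropanamide | CON(C)C(=O)CCc1ccc2c(c1)CCC(C)(C)O2 | intermediate
19 | 6-lithio-5,7-bis(methoxymethoxy)-2,2-dimethylchroman | [Li]c1c(OCOC)cc2c(c1OCOC)CCC(C)(C)O2 | intermediate
20 | lithium alkoxide adduct of 19 to amide 18 (racemic, transient) | [Li]OC(CCc1ccc2c(c1)CCC(C)(C)O2)(N(C)OC)c1c(OCOC)cc2c(c1OCOC)CCC(C)(C)O2 | intermediate
21 | 1-[5,7-bis(methoxymethoxy)-2,2-dimethylchroman-6-yl]-3-(2,2-dimethylchroman-6-yl)propan-1-one | CC1(C)CCc2cc(CCC(=O)c3c(OCOC)cc4c(c3OCOC)CCC(C)(C)O4)ccc2O1 | intermediate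
22 | 1-(5,7-dihydroxy-2,2-dimethylchroman-6-yl)-3-(2,2-dimethylchroman-6-yl)propan-1-one | CC1(C)CCc2cc(CCC(=O)c3c(O)cc4c(c3O)CCC(C)(C)O4)ccc2O1 | target

Total step count: 11
Longest linear sequence: 9 (steps 1–7, 10 and 11)

**Steps most likely to fail**

**Step 6.**
- Risk: the aryne may be drained by an ene reaction with the allylic methyl groups of the enal. It may also be lost through fluoride-induced self-condensation of the enal, or through capture of the quinone methide by a second aryne.
- Fallback: this sets out from phenol 2. O-alkylation with 3-chloro-3-methylbut-1-yne (K2CO3, catalytic KI, acetone, reflux) would give 1,3-bis(methoxymethoxy)-5-[(2-methylbut-3-yn-2-yl)oxy]benzene F1.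
- Heating F1 in xylene at about 140 °C would start an aromatic Claisen rearrangement, a [1,5]-hydrogen shift and an oxa-6π closure. Both ortho positions are equivalent, so a single product is expected, and the route is rejoined at chromene 12.

**Step 10.**
- Risk: deprotonation may leak from C6 to C8, or the doubly ortho-substituted aryllithium may take a proton from the α-CH2 of the amide instead of adding.
- Fallback: this avoids carbanion chemistry and sets out from chroman 13 and ester 17. Methanolic HCl would free 13 to 5,7-dihydroxy-2,2-dimethylchroman F2, and LiOH in aqueous THF followed by acidification would turn 17 into 3-(2,2-dimethylchroman-6-yl)propanoic acid F3.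
- Heating F2 and F3 in BF3·OEt2 (Friedel–Crafts acylation with Fries equilibration) would lead directly to target 22. This acylation has no built-in preference for C6 over C8, so the regioisomers would have to be separated by chromatography.

**Step 4.**
- Risk: the trimethylsilyl group may be lost by ipso-protonation of the very electron-rich ring once the free phenol meets work-up or silica. Hydride attack on the carbamate crowded by silicon may also be slow.
- Fallback: this never exposes the free silylphenol and sets out from phenol 2. NBS (CH2Cl2, −78 → 0 °C) should brominate the less hindered position ortho to the hydroxyl and give 2-bromo-3,5-bis(methoxymethoxy)phenol F4. (Me3Si)2NH in THF at reflux would then give [2-bromo-3,5-bis(methoxymethoxy)phenoxy]trimethylsilane F5.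
- n-BuLi (THF, −78 °C) would bring about bromine–lithium exchange and a retro-Brook O→C silyl shift to lithium 3,5-bis(methoxymethoxy)-2-(trimethylsilyl)phenoxide F6. Trapping F6 in the same flask with Tf2O rejoins the route at triflate 7.

**Further compounds**

F1 | step 6 | 1,3-bis(methoxymethoxy)-5-[(2-methylbut-3-yn-2-yl)oxy]benzene | C#CC(C)(C)Oc1cc(OCOC)cc(OCOC)c1
F2 | step 10 | 5,7-dihydroxy-2,2-dimethylchroman | CC1(C)CCc2c(O)cc(O)cc2O1
F3 | step 10 | 3-(2,2-dimethylchroman-6-yl)propanoic acid | OC(=O)CCc1ccc2c(c1)CCC(C)(C)O2
F4 | step 4 | 2-bromo-3,5-bis(methoxymethoxy)phenol | COCOc1cc(O)c(Br)c(OCOC)c1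
F5 | step 4 | [2-bromo-3,5-bis(methoxymethoxy)phenoxy]trimethylsilane | COCOc1cc(O[Si](C)(C)C)c(Br)c(OCOC)c1
F6 | step 4 | lithium 3,5-bis(methoxymethoxy)-2-(trimethylsilyl)phenoxide | [Li+].[O-]c1cc(OCOC)cc(OCOC)c1[Si](C)(C)C
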